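**Retrosynthetic overview**
1. Ring B (the ten-membered carbocycle) is closed last, at C2–C3, by an intramolecular nickel/chromium-catalysed Nozaki–Hiyama–Kishi coupling of an E-alkenyl iodide with a Z-enal; C3 acetylation ends the synthesis.
2. The C7–C8 bond joins fragment B (butenolide allyl acetate) and fragment C (iodo-diol) in an iridium-catalysed transfer-hydrogenative allylation that creates the α-methylene lactone, C7 and C8; the angelate is added next.
3. Ring A (the γ-lactone) is formed first: asymmetric nickel/chromium alkenylation of a Z-enal (from 4-methylbutenolide) with fragment A (a Z-β-iodoacrylate from methyl propiolate), then lactonisation; this sets C6.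
4. Fragment C comes from (E)-4-iodobut-3-en-2-one by catalytic asymmetric allylboration (sets C10) and ozonolysis/reduction.
5. Ring order: ring A (step 5), then ring B (step 13).

Assumption: the configuration is taken exactly as written in the SMILES, which is 3S,6S,7S,8R,10R with 1E and 4Z ring alkenes and a Z (angelate) ester in germacrane numbering (C6 lactone O–CH, C7 ring-fusion CH, C8 angelate CH, C10 tertiary carbinol, C3 acetate CH, C11–C13 acrylate unit), used throughout.

**Step 1**
Reactants: 1 methyl prop-2-ynoate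
Product: 3 methyl (2Z)-2-(hydroxymethyl)-3-iodoprop-2-enoate, via aluminium allenolate 2 (not isolated)
Conditions: Et2AlI (1.2 equiv), CH2Cl2, 0 °C; then CH2O gas (cracked paraformaldehyde), −78 to 0 °C; aq. potassium sodium tartrate
Reagents that add atoms: diethylaluminium iodide, CC[Al](I)CC; formaldehyde, C=O
Why: Iodoalumination of the ynoate gives the β-iodo aluminium allenolate 2, which adds to formaldehyde at the α-carbon anti to iodine (β-iodo Morita–Baylis–Hillman-type three-component coupling), so iodine ends cis to the ester (Z), the geometry needed for lactonisation in step 5.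

**Step 2**
Reactants: 3 methyl (2Z)-2-(hydroxymethyl)-3-iodoprop-2-enoate
Product: 4 methyl (2Z)-2-(acetoxymethyl)-3-iodoprop-2-enoate (fragment A)
Conditions: AcCl, 2,6-lutidine, CH2Cl2, 0 °C
Reagents that add atoms: acetyl chloride, CC(=O)Cl
Why: Plain O-acetylation with a hindered base that cannot displace the vinylic iodide by addition–elimination; the acetate is the leaving group used in step 9.

**Step 3**
Reactants: 5 4-methylfuran-2(5H)-one
Product: 7 (2Z)-4-[(tert-butyldimethylsilyl)oxy]-N-methoxy-N,3-dimethylbut-2-enamide, via hydroxy Weinreb amide 6 (not isolated)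
Conditions: MeNH(OMe)·HCl, Me3Al, CH2Cl2, 0 °C to rt; aq. potassium sodium tartrate quench, crude 6 not purified; TBSCl, imidazole, CH2Cl2, 0 °C
Reagents that add atoms: N,O-dimethylhydroxylamine hydrochloride, CNOC.Cl; tert-butyldimethylsilyl chloride, CC(C)(C)[Si](C)(C)Cl
Why: Weinreb aminolysis of the lactone by the aluminium amide opens the ring with the Z geometry inherited from the butenolide (the β,β-disubstituted alkene resists conjugate addition), and immediate silylation of the primary alcohol blocks relactonisation.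

**Step 4**
Reactants: 7 (2Z)-4-[(tert-butyldimethylsilyl)oxy]-N-methoxy-N,3-dimethylbut-2-enamide
Product: 8 (2Z)-4-[(tert-butyldimethylsilyl)oxy]-3-methylbut-2-enal
Conditions: i-Bu2AlH (1.2 equiv), THF, −78 °C; aq. potassium sodium tartrate
Reagents that add atoms: none
Why: Weinreb amide reduction stops at the stable aluminium chelate, which collapses only on work-up, giving the Z-enal without over-reduction or Z to E isomerisation at −78 °C.

**Step 5**
Reactants: 8 (2Z)-4-[(tert-butyldimethylsilyl)oxy]-3-methylbut-2-enal; 4 methyl (2Z)-2-(acetoxymethyl)-3-iodoprop-2-enoate (1.5 equiv)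
Product: 10 [(5S)-5-[(1Z)-3-[(tert-butyldimethylsilyl)oxy]-2-methylprop-1-en-1-yl]-2-oxo-2,5-dihydrofuran-3-yl]methyl acetate (fragment B), via hydroxy ester 9 (not isolated)
Conditions: CrCl2 (15 mol%), chiral 2-(4-isopropyloxazolin-2-yl)anilide methanesulfonamide ligand (17 mol%; the antipode that gives the S carbinol), proton sponge (17 mol%), NiCl2(2,9-dimethyl-1,10-phenanthroline) (2 mol%), Mn powder (2 equiv), Cp2ZrCl2 (1.2 equiv), LiCl (2 equiv), MeCN, rt; work-up, then PPTS (cat.), CH2Cl2, rt
Reagents that add atoms: none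
Why: Catalytic asymmetric Nozaki–Hiyama–Kishi alkenylation, in which zerovalent nickel inserts into the C–I bond, the alkenyl group passes with retention of geometry to the chiral sulfonamide–chromium complex and adds 1,2 to the enal on the ligand-controlled face to set C6 (S), after which the cis γ-alkoxy ester lactonises to the butenolide (ring A).

**Step 6**
Reactants: 11 but-3-yn-2-one
Product: 12 (3E)-4-iodobut-3-en-2-one
Conditions: NaI (1.5 equiv), AcOH, rt, 16 h; then 57% aq. HI (cat.), CH2Cl2, rt, dark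
Reagents that add atoms: sodium iodide, [Na+].[I-]
Why: Hydroiodination of the ynone (conjugate addition of iodide, then protonation) followed by acid/iodide equilibration gives the thermodynamically favoured E β-iodoenone.

**Step 7**
Reactants: 12 (3E)-4-iodobut-3-en-2-one
Product: 13 (1E,3R)-1-iodo-3-methylhexa-1,5-dien-3-ol
Conditions: CH2=CHCH2B(O-i-Pr)2 (1.5 equiv), (R)-3,3′-dibromo-BINOL (15 mol%), PhCF3/PhMe 3:1, −35 °C
Reagents that add atoms: diisopropyl allylboronate, C=CCB(OC(C)C)OC(C)C
Why: Chiral-diol-catalysed asymmetric allylboration of a ketone, in which exchange of one isopropoxy group for the BINOL gives a more Lewis-acidic chiral boronate that adds 1,2 through a closed chair transition state with the iodovinyl group as the large substituent, setting C10 (R expected by analogy with aryl and alkenyl methyl ketones; the antipodal catalyst is used if the sense proves opposite).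

**Step 8**
Reactants: 13 (1E,3R)-1-iodo-3-methylhexa-1,5-dien-3-ol
Product: 15 (3R,4E)-5-iodo-3-methylpent-4-ene-1,3-diol (fragment C), via hydroxy aldehyde 14 (not isolated)
Conditions: O3, CH2Cl2/MeOH 4:1, −78 °C, Sudan Red 7B end-point; then NaBH4, −78 to 0 °C
Reagents that add atoms: ozone, [O-][O+]=O
Why: Ozonolysis cleaves the monosubstituted terminal alkene much faster than the iodine-deactivated 1,2-disubstituted alkene, and in-situ borohydride reduction gives the primary alcohol without isolating the elimination-prone β-hydroxy aldehyde 14, leaving C10 untouched.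

**Step 9**
Reactants: 10 [(5S)-5-[(1Z)-3-[(tert-butyldimethylsilyl)oxy]-2-methylprop-1-en-1-yl]-2-oxo-2,5-dihydrofuran-3-yl]methyl acetate (1.0 equiv); 15 (3R,4E)-5-iodo-3-methylpent-4-ene-1,3-diol (1.3 equiv)
Product: 16 (4S,5S)-5-[(1Z)-3-[(tert-butyldimethylsilyl)oxy]-2-methylprop-1-en-1-yl]-4-[(1R,3R,4E)-1,3-dihydroxy-5-iodo-3-methylpent-4-en-1-yl]-3-methylideneoxolan-2-one
Conditions: [Ir(cod)Cl]2 (2.5 mol%), BIPHEP (5 mol%), 4-cyano-3-nitrobenzoic acid (10 mol%), K3PO4 (10 mol%), degassed THF (0.5 M), 60 °C, 24 h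
Reagents that add atoms: none
Why: Proposed new method: iridium-catalysed transfer-hydrogenative carbonyl allylation from the alcohol oxidation level with a butenolide-embedded 2-acylallyl acetate as allyl donor; the cyclometalated trivalent-iridium C,O-benzoate alkoxide of 15 undergoes β-hydride elimination to aldehyde 14 (present only transiently, which suppresses its retro-aldol and elimination pathways), loss of acid gives monovalent iridium that ionises the activated allylic acetate 10 to a 2-acyl π-allyl complex, and its σ-allyl form with iridium on the exocyclic CH2 adds to the aldehyde through a closed chair transition state at ring carbon C7 anti to the C6 alkenyl group (C7 S, trans-lactone) with the aldehyde chain equatorial (C8 R) while the double bond moves exocyclic to give the α-methylene lactone, after which alcohol exchange releases 16 and acetic acid; the closest known reaction types are the iridium-catalysed 2-(alkoxycarbonyl)allylation of primary alcohols with acyclic 2-(alkoxycarbonyl)allyl carboxylates or carbonates and the zinc Barbier addition of 3-(bromomethyl)butenolides to aldehydes, the cyclic stereodefined donor and the diol/alkenyl iodide partner being untested.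

**Step 10**
Reactants: 16 (4S,5S)-5-[(1Z)-3-[(tert-butyldimethylsilyl)oxy]-2-methylprop-1-en-1-yl]-4-[(1R,3R,4E)-1,3-dihydroxy-5-iodo-3-methylpent-4-en-1-yl]-3-methylideneoxolan-2-one; 17 (2Z)-2-methylbut-2-enoic acid (angelic acid, 4 equiv)
Product: 19 (1R,3R,4E)-1-[(2S,3S)-2-[(1Z)-3-[(tert-butyldimethylsilyl)oxy]-2-methylprop-1-en-1-yl]-4-methylidene-5-oxooxolan-3-yl]-3-hydroxy-5-iodo-3-methylpent-4-en-1-yl (2Z)-2-methylbut-2-enoate, via mixed anhydride 18 (not isolated)
Conditions: 2,4,6-trichlorobenzoyl chloride (4 equiv), Et3N (4.4 equiv), PhMe, rt, 2 h; then 16, PhMe, 75 °C, 36 h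
Reagents that add atoms: none
Why: Yamaguchi-type mixed-anhydride esterification run without a nucleophilic catalyst, a protocol that transfers the angeloyl group without Z to E isomerisation to the tiglate, acylating the secondary C8 hydroxyl while the tertiary C10 hydroxyl is inert.

**Step 11**
Reactants: 19 (the silyl ether angelate)
Product: 20 (1R,3R,4E)-3-hydroxy-1-[(2S,3S)-2-[(1Z)-3-hydroxy-2-methylprop-1-en-1-yl]-4-methylidene-5-oxooxolan-3-yl]-5-iodo-3-methylpent-4-en-1-yl (2Z)-2-methylbut-2-enoate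
Conditions: HF·pyridine, pyridine, THF, 0 °C to rt
Reagents that add atoms: none
Why: Buffered fluoride desilylation removes the primary allylic silyl ether, and the esters, lactone, alkenyl iodide and tertiary allylic alcohol are stable to it.

**Step 12**
Reactants: 20 (the primary allylic alcohol)
Product: 21 (1R,3R,4E)-3-hydroxy-5-iodo-3-methyl-1-[(2S,3S)-4-methylidene-2-[(1Z)-2-methyl-3-oxoprop-1-en-1-yl]-5-oxooxolan-3-yl]pent-4-en-1-yl (2Z)-2-methylbut-2-enoate
Conditions: MnO2 (20 equiv), CH2Cl2, rt
Reagents that add atoms: none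
Why: Allylic oxidation with MnO2 touches only the primary allylic alcohol (the tertiary allylic alcohol cannot be oxidised) under neutral heterogeneous conditions that preserve the Z geometry of the enal.

**Step 13**
Reactants: 21 (the iodo-enal)
Product: 22 (3aS,4R,6R,7E,9S,10Z,11aS)-6,9-dihydroxy-6,10-dimethyl-3-methylidene-2-oxo-2,3,3a,4,5,6,9,11a-octahydrocyclodeca[b]furan-4-yl (2Z)-2-methylbut-2-enoate
Conditions: CrCl2 (20 mol%), chiral 2-(4-isopropyloxazolin-2-yl)anilide methanesulfonamide ligand (22 mol%; the antipode that gives the 3S carbinol), proton sponge (22 mol%), NiCl2(2,9-dimethyl-1,10-phenanthroline) (5 mol%), Mn powder (3 equiv), Cp2ZrCl2 (2.2 equiv), LiCl (3 equiv), MeCN, rt, 21 added by syringe pump over 12 h (final 2 mM)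
Reagents that add atoms: none
Why: Intramolecular Nozaki–Hiyama–Kishi reaction, in which nickel-catalysed activation of the E-alkenyl iodide, transmetalation to chromium and chemoselective 1,2-addition to the enal (esters, α-methylene lactone and free hydroxyl tolerated) close ring B at C2–C3 under high dilution with retention of the E geometry, the chiral sulfonamide on chromium being chosen to favour the 3S carbinol.

**Step 14**
Reactants: 22 (the macrocyclic diol)
Product: 23 (3aS,4R,6R,7E,9S,10Z,11aS)-9-(acetyloxy)-6-hydroxy-6,10-dimethyl-3-methylidene-2-oxo-2,3,3a,4,5,6,9,11a-octahydrocyclodeca[b]furan-4-yl (2Z)-2-methylbut-2-enoate (target)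
Conditions: Ac2O (1.5 equiv), pyridine, DMAP (5 mol%), CH2Cl2, 0 °C
Reagents that add atoms: acetic anhydride, CC(=O)OC(C)=O
Why: Standard acetylation, in which the secondary allylic C3 hydroxyl is acylated at 0 °C while the hindered tertiary C10 hydroxyl is not.

**Compound list**
1 | methyl prop-2-ynoate | C#CC(=O)OC | starting material
2 | diethylaluminium 3-iodo-1-methoxypropa-1,2-dien-1-olate (aluminium allenolate) | CC[Al](CC)OC(OC)=C=CI | intermediate
3 | methyl (2Z)-2-(hydroxymethyl)-3-iodoprop-2-enoate | I/C=C(/CO)C(=O)OC | intermediate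
4 | methyl (2Z)-2-(acetoxymethyl)-3-iodoprop-2-enoate (fragment A) | I/C=C(/COC(C)=O)C(=O)OC | intermediate
5 | 4-methylfuran-2(5H)-one | CC1=CC(=O)OC1 | starting material
6 | (2Z)-4-hydroxy-N-methoxy-N,3-dimethylbut-2-enamide | CON(C)C(=O)/C=C(/C)CO | intermediate
7 | (2Z)-4-[(tert-butyldimethylsilyl)oxy]-N-methoxy-N,3-dimethylbut-2-enamide | CON(C)C(=O)/C=C(/C)CO[Si](C)(C)C(C)(C)C | intermediate
8 | (2Z)-4-[(tert-butyldimethylsilyl)oxy]-3-methylbut-2-enal | O=C/C=C(/C)CO[Si](C)(C)C(C)(C)C | intermediate
9 | methyl (2Z,4S,5Z)-2-(acetoxymethyl)-7-[(tert-butyldimethylsilyl)oxy]-4-hydroxy-6-methylhepta-2,5-dienoate | O[C@@H](/C=C(/C)CO[Si](C)(C)C(C)(C)C)/C=C(/COC(C)=O)C(=O)OC | intermediate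
10 | [(5S)-5-[(1Z)-3-[(tert-butyldimethylsilyl)oxy]-2-methylprop-1-en-1-yl]-2-oxo-2,5-dihydrofuran-3-yl]methyl acetate (fragment B) | O=C1O[C@@H](/C=C(/C)CO[Si](C)(C)C(C)(C)C)C=C1COC(C)=O | intermediate
11 | but-3-yn-2-one | CC(=O)C#C | starting material
12 | (3E)-4-iodobut-3-en-2-one | CC(=O)/C=C/I | intermediate
13 | (1E,3R)-1-iodo-3-methylhexa-1,5-dien-3-ol | C=CC[C@@](C)(O)/C=C/I | intermediate
14 | (3R,4E)-3-hydroxy-5-iodo-3-methylpent-4-enal | O=CC[C@@](C)(O)/C=C/I | intermediate
15 | (3R,4E)-5-iodo-3-methylpent-4-ene-1,3-diol (fragment C) | OCC[C@@](C)(O)/C=C/I | intermediate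
16 | (4S,5S)-5-[(1Z)-3-[(tert-butyldimethylsilyl)oxy]-2-methylprop-1-en-1-yl]-4-[(1R,3R,4E)-1,3-dihydroxy-5-iodo-3-methylpent-4-en-1-yl]-3-methylideneoxolan-2-one | C=C1C(=O)O[C@@H](/C=C(/C)CO[Si](C)(C)C(C)(C)C)[C@@H]1[C@H](O)C[C@@](C)(O)/C=C/I | intermediate
17 | (2Z)-2-methylbut-2-enoic acid (angelic acid) | C/C=C(/C)C(=O)O | starting material
18 | (2Z)-2-methylbut-2-enoic 2,4,6-trichlorobenzoic anhydride | C/C=C(/C)C(=O)OC(=O)c1c(Cl)cc(Cl)cc1Cl | intermediate
19 | (1R,3R,4E)-1-[(2S,3S)-2-[(1Z)-3-[(tert-butyldimethylsilyl)oxy]-2-methylprop-1-en-1-yl]-4-methylidene-5-oxooxolan-3-yl]-3-hydroxy-5-iodo-3-methylpent-4-en-1-yl (2Z)-2-methylbut-2-enoate | C=C1C(=O)O[C@@H](/C=C(/C)CO[Si](C)(C)C(C)(C)C)[C@@H]1[C@H](OC(=O)/C(C)=C\C)C[C@@](C)(O)/C=C/I | intermediate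
20 | (1R,3R,4E)-3-hydroxy-1-[(2S,3S)-2-[(1Z)-3-hydroxy-2-methylprop-1-en-1-yl]-4-methylidene-5-oxooxolan-3-yl]-5-iodo-3-methylpent-4-en-1-yl (2Z)-2-methylbut-2-enoate | C=C1C(=O)O[C@@H](/C=C(/C)CO)[C@@H]1[C@H](OC(=O)/C(C)=C\C)C[C@@](C)(O)/C=C/I | intermediate
21 | (1R,3R,4E)-3-hydroxy-5-iodo-3-methyl-1-[(2S,3S)-4-methylidene-2-[(1Z)-2-methyl-3-oxoprop-1-en-1-yl]-5-oxooxolan-3-yl]pent-4-en-1-yl (2Z)-2-methylbut-2-enoate | C=C1C(=O)O[C@@H](/C=C(/C)C=O)[C@@H]1[C@H](OC(=O)/C(C)=C\C)C[C@@](C)(O)/C=C/I | intermediate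
22 | (3aS,4R,6R,7E,9S,10Z,11aS)-6,9-dihydroxy-6,10-dimethyl-3-methylidene-2-oxo-2,3,3a,4,5,6,9,11a-octahydrocyclodeca[b]furan-4-yl (2Z)-2-methylbut-2-enoate | C=C1C(=O)O[C@H]2/C=C(/C)[C@@H](O)/C=C/[C@](C)(O)C[C@@H](OC(=O)/C(C)=C\C)[C@H]12 | intermediate
23 | (3aS,4R,6R,7E,9S,10Z,11aS)-9-(acetyloxy)-6-hydroxy-6,10-dimethyl-3-methylidene-2-oxo-2,3,3a,4,5,6,9,11a-octahydrocyclodeca[b]furan-4-yl (2Z)-2-methylbut-2-enoate | C=C1C(=O)O[C@H]2/C=C(/C)[C@@H](OC(C)=O)/C=C/[C@](C)(O)C[C@@H](OC(=O)/C(C)=C\C)[C@H]12 | target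

**Step count and risks**
Total step count: 14. Longest linear sequence: 9 steps (steps 3, 4, 5, 9–14 from 4-methylfuran-2(5H)-one; the branches from methyl propiolate and from but-3-yn-2-one are equally long).

The three steps most likely to fail:

Step 5 (asymmetric alkenylation/lactonisation). The activated allylic acetate of 4 could be ionised by zerovalent nickel, and the enantioselectivity with a cis-β-iodoacrylate is unproven. The fallback sets out from enal 8 and returns at 10. Enantioselective vinyl transfer to 8 (divinylzinc from CH2=CHMgBr and ZnCl2, 3-exo-morpholinoisoborneol 10 mol%, antipode chosen for the R alcohol, toluene, −20 °C) gives (3R,4Z)-6-[(tert-butyldimethylsilyl)oxy]-5-methylhexa-1,4-dien-3-ol F1. Commercial 2-(bromomethyl)prop-2-enoic acid is converted with KOAc in AcOH into 2-(acetoxymethyl)prop-2-enoic acid F2. Carbodiimide esterification of F1 with F2 (DIC, DMAP cat., CH2Cl2, 0 °C) gives (3R,4Z)-6-[(tert-butyldimethylsilyl)oxy]-5-methylhexa-1,4-dien-3-yl 2-(acetoxymethyl)prop-2-enoate F3. Ring-closing metathesis between its vinyl and acrylate ends (second-generation Grubbs catalyst RuCl2(H2IMes)(PCy3)(=CHPh), toluene, 80 °C) then closes ring A to 10.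

Step 9 (the proposed new iridium coupling). Possible failures are base-induced epimerisation of the acidic C6–H of 10, translactonisation of 16 to the C8 lactone at 60 °C, and insertion of monovalent iridium into the C–I bond. The fallback uses known chemistry, sets out from 10 and 15, and returns at 16. The acetate of 10 is removed under neutral conditions (Candida antarctica lipase B, n-butanol, MTBE, 30 °C) to give (5S)-5-[(1Z)-3-[(tert-butyldimethylsilyl)oxy]-2-methylprop-1-en-1-yl]-3-(hydroxymethyl)furan-2(5H)-one F4. An Appel reaction (CBr4, PPh3, CH2Cl2, 0 °C) converts it into (5S)-3-(bromomethyl)-5-[(1Z)-3-[(tert-butyldimethylsilyl)oxy]-2-methylprop-1-en-1-yl]furan-2(5H)-one F5. Diol 15 is oxidised at the primary hydroxyl only (TEMPO cat., PhI(OAc)2, CH2Cl2) to aldehyde 14, which is used at once. Zinc-mediated Barbier allylation of 14 with F5 (Zn dust, THF/sat. aq. NH4Cl, 0 °C) gives 16 through the same chair transition state, with attack anti to the C6 substituent.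

Step 13 (ring B closure). The ten-membered ring may form with low or wrong selectivity at C3, because ligand control competes with the conformational bias of the closing ring. The fallback sets out from 21 and returns at 22, and fixes C3 by ketone reduction instead of in the C–C bond-forming event. Compound 21 is cyclised without stereocontrol (CrCl2 6 equiv, NiCl2 1 mol%, DMSO/THF, 2 mM), giving 22 together with its C3 epimer (3aS,4R,6R,7E,9R,10Z,11aS)-6,9-dihydroxy-6,10-dimethyl-3-methylidene-2-oxo-2,3,3a,4,5,6,9,11a-octahydrocyclodeca[b]furan-4-yl (2Z)-2-methylbut-2-enoate F6. The mixture is oxidised with MnO2 to the single cross-conjugated dienone (3aS,4R,6R,7E,10Z,11aS)-6-hydroxy-6,10-dimethyl-3-methylidene-2,9-dioxo-2,3,3a,4,5,6,9,11a-octahydrocyclodeca[b]furan-4-yl (2Z)-2-methylbut-2-enoate F7. Reagent-controlled 1,2-reduction (2-methyl-CBS-oxazaborolidine of the appropriate antipode, catecholborane, toluene, −78 °C) then gives 22.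

**Further compounds**
F1 | step 5 | (3R,4Z)-6-[(tert-butyldimethylsilyl)oxy]-5-methylhexa-1,4-dien-3-ol | O[C@@H](/C=C(/C)CO[Si](C)(C)C(C)(C)C)C=C
F2 | step 5 | 2-(acetoxymethyl)prop-2-enoic acid | C=C(COC(C)=O)C(=O)O
F3 | step 5 | (3R,4Z)-6-[(tert-butyldimethylsilyl)oxy]-5-methylhexa-1,4-dien-3-yl 2-(acetoxymethyl)prop-2-enoate | C=C(COC(C)=O)C(=O)O[C@@H](/C=C(/C)CO[Si](C)(C)C(C)(C)C)C=C
F4 | step 9 | (5S)-5-[(1Z)-3-[(tert-butyldimethylsilyl)oxy]-2-methylprop-1-en-1-yl]-3-(hydroxymethyl)furan-2(5H)-one | O=C1O[C@@H](/C=C(/C)CO[Si](C)(C)C(C)(C)C)C=C1CO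
F5 | step 9 | (5S)-3-(bromomethyl)-5-[(1Z)-3-[(tert-butyldimethylsilyl)oxy]-2-methylprop-1-en-1-yl]furan-2(5H)-one | O=C1O[C@@H](/C=C(/C)CO[Si](C)(C)C(C)(C)C)C=C1CBr
F6 | step 13 | (3aS,4R,6R,7E,9R,10Z,11aS)-6,9-dihydroxy-6,10-dimethyl-3-methylidene-2-oxo-2,3,3a,4,5,6,9,11a-octahydrocyclodeca[b]furan-4-yl (2Z)-2-methylbut-2-enoate | C=C1C(=O)O[C@H]2/C=C(/C)[C@H](O)/C=C/[C@](C)(O)C[C@@H](OC(=O)/C(C)=C\C)[C@H]12
F7 | step 13 | (3aS,4R,6R,7E,10Z,11aS)-6-hydroxy-6,10-dimethyl-3-methylidene-2,9-dioxo-2,3,3a,4,5,6,9,11a-octahydrocyclodeca[b]furan-4-yl (2Z)-2-methylbut-2-enoate | C=C1C(=O)O[C@H]2/C=C(/C)C(=O)/C=C/[C@](C)(O)C[C@@H](OC(=O)/C(C)=C\C)[C@H]12
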